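**Retrosynthetic overview**

1. The C5–CH2 bond of the β-alkoxy ketone (oxolane C5 to the α-carbon of the aryl ketone) is cut to a C5 oxolanylium ion and the enol silane of acetovanillone (Mukaiyama-type union).
2. The cation is not taken from a lactol: its O1–C2 bond is cut as well, back to an open-chain cis-3,4-epoxy aldehyde whose carbonyl oxygen becomes O1. Ring order: temporary oxirane (step 2), then the oxolane, the only ring of the target, closed in the key step itself.
3. Enabling feature: C5 carries the ring oxygen O1 and lies β to the ketone (O1–C5–CH2–C=O), and the C3 oxygen sits 1,3 to C5 across the oxolane and threo to the C2–O1 bond, which is the trace of an anti-opened cis-oxirane.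
4. Stereochemistry: one catalytic asymmetric epoxidation sets the oxirane; in the key step C2 arises by inversion, C3 is carried over and C5 is relayed from C3 (1,3-cis), giving the all-cis ring.
5. The epoxy aldehyde comes from eugenyl acetate and but-3-en-1-ol by Z-selective cross-metathesis, epoxidation and oxidation; deacetylation ends the route.

Key step: step 5

Remark: the facial sense of the vanadium–bishydroxamic acid epoxidation (step 2) is assumed to follow the model reported for (Z)-homoallylic alcohols; the ligand antipode meant is the one that delivers the (2S,3R)-oxirane 4.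

**Route**

Step 1
Reactants: 1 4-allyl-2-methoxyphenyl acetate (eugenyl acetate); 2 but-3-en-1-ol
Product: 3 4-[(2Z)-5-hydroxypent-2-en-1-yl]-2-methoxyphenyl acetate
Conditions: cyclometalated Ru(NHC) nitrato Z-selective metathesis catalyst (3 mol %), 2 (3 equiv), THF, 35 °C, static vacuum
Reagents that add atoms: none
Why: Z-selective olefin cross-metathesis; the cyclometalated catalyst reacts through syn-substituted metallacyclobutanes and should join an allylarene and a terminal alkenol as the Z-alkene (ethene removed, 2 in excess), tolerating the aryl acetate and the free alcohol; no stereocentre is formed.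

Step 2
Reactants: 3 4-[(2Z)-5-hydroxypent-2-en-1-yl]-2-methoxyphenyl acetate
Product: 4 4-{[(2S,3R)-3-(2-hydroxyethyl)oxiran-2-yl]methyl}-2-methoxyphenyl acetate (cis-oxirane)
Conditions: VO(O-i-Pr)3 (2 mol %), chiral bishydroxamic acid ligand (4 mol %), cumene hydroperoxide (1.5 equiv), toluene, 0 °C to rt
Reagents that add atoms: cumene hydroperoxide, CC(C)(OO)c1ccccc1
Why: Hydroxyl-directed vanadium-catalysed asymmetric epoxidation of a (Z)-homoallylic alcohol; oxygen is delivered syn from the alkoxide-bound vanadium peroxide, so the Z-alkene becomes the cis-oxirane and the ligand antipode selects the face, setting both oxirane stereocentres at once.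

Step 3
Reactants: 4 4-{[(2S,3R)-3-(2-hydroxyethyl)oxiran-2-yl]methyl}-2-methoxyphenyl acetate
Product: 5 2-methoxy-4-{[(2S,3R)-3-(2-oxoethyl)oxiran-2-yl]methyl}phenyl acetate
Conditions: Dess–Martin periodinane (1.3 equiv), NaHCO3 (5 equiv), CH2Cl2, 0 °C; pentane–Et2O, filtration, used crude at once
Reagents that add atoms: none
Why: Dess–Martin oxidation under bicarbonate buffer is neutral and fast, so the β,γ-epoxy aldehyde should form without base-induced β-elimination; the stereocentres are not touched.

Step 4
Reactants: 6 1-(4-hydroxy-3-methoxyphenyl)ethan-1-one (acetovanillone)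
Product: 7 trimethyl({1-[3-methoxy-4-(trimethylsilyloxy)phenyl]ethenyl}oxy)silane
Conditions: TMSOTf (2.3 equiv), Et3N (3 equiv), CH2Cl2, 0 °C; pentane trituration, filtration
Reagents that add atoms: trimethylsilyl trifluoromethanesulfonate, C[Si](C)(C)OS(=O)(=O)C(F)(F)F
Why: Soft enolisation with silyl triflate and amine converts the methyl ketone into its trimethylsilyl enol ether and caps the phenol as its silyl ether in the same operation; no stereocentre.

Step 5
Reactants: 5 2-methoxy-4-{[(2S,3R)-3-(2-oxoethyl)oxiran-2-yl]methyl}phenyl acetate; 7 trimethyl({1-[3-methoxy-4-(trimethylsilyloxy)phenyl]ethenyl}oxy)silane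
Product: 10 4-{[(2R,3R,5R)-3-hydroxy-5-[2-(4-hydroxy-3-methoxyphenyl)-2-oxoethyl]oxolan-2-yl]methyl}-2-methoxyphenyl acetate, via oxolanylium triflate 8 (not isolated), via bis(trimethylsilyl) ether 9 (not isolated)
Conditions: 7 (1.5 equiv), TMSOTf (0.2 equiv), 2,6-di-tert-butyl-4-methylpyridine (0.1 equiv), CH2Cl2, −78 °C; then 1 M HCl, THF, 0 °C
Reagents that add atoms: none
Why: Proposed new method: TMSOTf activates the oxirane oxygen of 5, the aldehyde oxygen then opens the oxirane at the arylmethyl-bearing carbon from the rear (5-endo epoxide opening, the only ring closure, which makes the oxolane) to give the 3-silyloxy oxocarbenium ion 8, and the enol silane 7 adds to C5 of 8 in a Mukaiyama-type step that passes its silyl group on as new TMSOTf, leaving 9, which dilute acid desilylates to 10. The closest known reaction types are carbonyl-oxygen participation in acid-induced epoxide opening (keto epoxide to bicyclic ketal), the 5-endo cyclisation of 3,4-epoxy alcohols to oxolan-3-ols, and the Lewis-acid addition of enol silanes to 3-oxy-substituted furanosyl cations; their union, with an aldehyde oxygen as ring-closing nucleophile and an external carbon terminator, is the new element. C2 is set by stereospecific inversion at the oxirane carbon and C3 is carried over, so the cis-oxirane maps onto the 2,3-cis oxolane. C5 is set by substrate control: 8 should react through the envelope with pseudoaxial C3–OSiMe3 and pseudoequatorial C2 arylmethyl group and take the nucleophile on the inside face, cis to the C3 oxygen (the 1,3-cis rule of 3-alkoxy five-membered oxocarbenium ions), which gives the all-cis ring. The step needs oxirane activation to outrun direct addition to the aldehyde and the carbonyl oxygen to outrun the arene: TMSOTf couples enol silanes with oxocarbenium ions but hardly with free aldehydes at −78 °C, the aryl acetate keeps the arene too electron-poor for phenonium participation, and the 4-exo alternative would give a strained oxetanylium ion.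

Step 6
Reactants: 10 4-{[(2R,3R,5R)-3-hydroxy-5-[2-(4-hydroxy-3-methoxyphenyl)-2-oxoethyl]oxolan-2-yl]methyl}-2-methoxyphenyl acetate
Product: 11 renealtin A, 2-[(2R,4R,5R)-4-hydroxy-5-[(4-hydroxy-3-methoxyphenyl)methyl]oxolan-2-yl]-1-(4-hydroxy-3-methoxyphenyl)ethan-1-one
Conditions: K2CO3 (0.3 equiv), MeOH, 0 °C; aq. NH4Cl
Reagents that add atoms: none
Why: Base-catalysed transesterification (Zemplén-type methanolysis) should remove the aryl acetate quickly at 0 °C, while the phenoxide of the aryl ketone disfavours enolisation and hence retro-oxa-Michael epimerisation at C5; no stereocentre is changed.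

**Compound list**

1 | 4-allyl-2-methoxyphenyl acetate (eugenyl acetate) | C=CCc1ccc(OC(C)=O)c(OC)c1 | starting material
2 | but-3-en-1-ol | C=CCCO | starting material
3 | 4-[(2Z)-5-hydroxypent-2-en-1-yl]-2-methoxyphenyl acetate | OCC/C=C\Cc1ccc(OC(C)=O)c(OC)c1 | intermediate
4 | 4-{[(2S,3R)-3-(2-hydroxyethyl)oxiran-2-yl]methyl}-2-methoxyphenyl acetate | OCC[C@@H]1[C@H](Cc2ccc(OC(C)=O)c(OC)c2)O1 | intermediate
5 | 2-methoxy-4-{[(2S,3R)-3-(2-oxoethyl)oxiran-2-yl]methyl}phenyl acetate | O=CC[C@@H]1[C@H](Cc2ccc(OC(C)=O)c(OC)c2)O1 | intermediate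
6 | 1-(4-hydroxy-3-methoxyphenyl)ethan-1-one (acetovanillone) | CC(=O)c1ccc(O)c(OC)c1 | starting material
7 | trimethyl({1-[3-methoxy-4-(trimethylsilyloxy)phenyl]ethenyl}oxy)silane | C=C(O[Si](C)(C)C)c1ccc(O[Si](C)(C)C)c(OC)c1 | intermediate
8 | (2R,3R)-2-[(4-acetoxy-3-methoxyphenyl)methyl]-3-(trimethylsilyloxy)-3,4-dihydro-2H-furan-1-ium trifluoromethanesulfonate | COc1cc(C[C@H]2[O+]=CC[C@H]2O[Si](C)(C)C)ccc1OC(C)=O.[O-]S(=O)(=O)C(F)(F)F | intermediate
9 | 4-{[(2R,3R,5R)-5-{2-[3-methoxy-4-(trimethylsilyloxy)phenyl]-2-oxoethyl}-3-(trimethylsilyloxy)oxolan-2-yl]methyl}-2-methoxyphenyl acetate | COc1cc(C[C@H]2O[C@@H](CC(=O)c3ccc(O[Si](C)(C)C)c(OC)c3)C[C@H]2O[Si](C)(C)C)ccc1OC(C)=O | intermediate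
10 | 4-{[(2R,3R,5R)-3-hydroxy-5-[2-(4-hydroxy-3-methoxyphenyl)-2-oxoethyl]oxolan-2-yl]methyl}-2-methoxyphenyl acetate | COc1cc(C[C@H]2O[C@@H](CC(=O)c3ccc(O)c(OC)c3)C[C@H]2O)ccc1OC(C)=O | intermediate
11 | renealtin A, 2-[(2R,4R,5R)-4-hydroxy-5-[(4-hydroxy-3-methoxyphenyl)methyl]oxolan-2-yl]-1-(4-hydroxy-3-methoxyphenyl)ethan-1-one | COc1cc(C[C@H]2O[C@@H](CC(=O)c3ccc(O)c(OC)c3)C[C@H]2O)ccc1O | target

**Count**

Total step count: 6. Longest linear sequence: 5 steps (1, 2, 3, 5, 6).

**Steps most likely to fail**

1. Step 5 (proposed new method). The enol silane may add to the aldehyde before the oxirane has been opened. The activated oxirane may also be opened by triflate and then closed with net retention at C2, or it may rearrange by hydride shift, so that the cascade is diverted or its fidelity at C2 and C5 is eroded. Fallback with known chemistry (bond first, ring second): setting out from 5, a BF3·OEt2-mediated Mukaiyama aldol addition of 7 at −78 °C with cold aqueous quench should give, by open-chain 1,3-anti induction from the β-oxygen, the hydroxy ketone 4-{[(2S,3R)-3-[(2R)-2-hydroxy-4-(4-hydroxy-3-methoxyphenyl)-4-oxobutyl]oxiran-2-yl]methyl}-2-methoxyphenyl acetate F1. Catalytic camphorsulfonic acid in CH2Cl2 would then close the oxolane by 5-endo opening of the 3,4-epoxy alcohol with inversion, which comes back to the route at 10.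

2. Step 3. β-Elimination of the β,γ-epoxy aldehyde to the γ-hydroxy enal may occur during oxidation, work-up or handling. Fallback (ring first, at the acid oxidation level, so that the free aldehyde never accumulates): setting out from 4, TEMPO/PhI(OAc)2 in MeCN–H2O would give {(2R,3S)-3-[(4-acetoxy-3-methoxyphenyl)methyl]oxiran-2-yl}acetic acid F2. With catalytic camphorsulfonic acid this should lactonise by 5-endo attack of the carboxyl group with inversion to 4-{[(2R,3R)-3-hydroxy-5-oxooxolan-2-yl]methyl}-2-methoxyphenyl acetate F3. Disiamylborane in THF would reduce the lactone, but not the aryl acetate, to the lactol 4-{[(2R,3R)-3,5-dihydroxyoxolan-2-yl]methyl}-2-methoxyphenyl acetate F4. TMSCl/Et3N would give 2-methoxy-4-{[(2R,3R)-3,5-bis(trimethylsilyloxy)oxolan-2-yl]methyl}phenyl acetate F5. TMSOTf-catalysed C-glycosylation of F5 with 7 at −78 °C (the established 1,3-cis addition to 3-oxy furanosyl cations) would pass through 8 and come back to the route at 9, which the acid work-up of step 5 turns into 10.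

3. Step 1. Statistical partition between cross- and homo-coupling and erosion of Z-selectivity by secondary metathesis would carry the E-alkene, and later the trans-oxirane, forward. Fallback (carbonyl olefination instead of metathesis): setting out from 1, ozonolysis (O3, CH2Cl2, −78 °C; PPh3) would give 2-methoxy-4-(2-oxoethyl)phenyl acetate F6. Salt-free Wittig olefination with the ylide from [3-(tert-butyldimethylsilyloxy)propyl]triphenylphosphonium bromide and NaHMDS (THF, −78 °C) should give 4-[(2Z)-5-(tert-butyldimethylsilyloxy)pent-2-en-1-yl]-2-methoxyphenyl acetate F7. HF·pyridine in THF would free the alcohol and come back to the route at 3.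

**Further compounds**

F1 | step 5 | 4-{[(2S,3R)-3-[(2R)-2-hydroxy-4-(4-hydroxy-3-methoxyphenyl)-4-oxobutyl]oxiran-2-yl]methyl}-2-methoxyphenyl acetate | O[C@@H](CC(=O)c1ccc(O)c(OC)c1)C[C@@H]1[C@H](Cc2ccc(OC(C)=O)c(OC)c2)O1
F2 | step 3 | {(2R,3S)-3-[(4-acetoxy-3-methoxyphenyl)methyl]oxiran-2-yl}acetic acid | OC(=O)C[C@@H]1[C@H](Cc2ccc(OC(C)=O)c(OC)c2)O1
F3 | step 3 | 4-{[(2R,3R)-3-hydroxy-5-oxooxolan-2-yl]methyl}-2-methoxyphenyl acetate | COc1cc(C[C@H]2OC(=O)C[C@H]2O)ccc1OC(C)=O
F4 | step 3 | 4-{[(2R,3R)-3,5-dihydroxyoxolan-2-yl]methyl}-2-methoxyphenyl acetate (anomer mixture) | COc1cc(C[C@H]2OC(O)C[C@H]2O)ccc1OC(C)=O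
F5 | step 3 | 2-methoxy-4-{[(2R,3R)-3,5-bis(trimethylsilyloxy)oxolan-2-yl]methyl}phenyl acetate (anomer mixture) | COc1cc(C[C@H]2OC(O[Si](C)(C)C)C[C@H]2O[Si](C)(C)C)ccc1OC(C)=O
F6 | step 1 | 2-methoxy-4-(2-oxoethyl)phenyl acetate | O=CCc1ccc(OC(C)=O)c(OC)c1
F7 | step 1 | 4-[(2Z)-5-(tert-butyldimethylsilyloxy)pent-2-en-1-yl]-2-methoxyphenyl acetate | CC(C)(C)[Si](C)(C)OCC/C=C\Cc1ccc(OC(C)=O)c(OC)c1
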